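**Retrosynthetic overview**

- The target is a depside: ring B is olivetolic acid acylated on O4, and ring A is a 3-chloro-2-hydroxy-4-methoxy-6-propylbenzoyl unit. The last disconnection is the benzyl ester that masks the ring B carboxylic acid.
- The plan rests on ring A being a chlorinated tetraketide-type resorcylate. C1 (bearing the depside carbonyl), C2 (OH) and C3 (Cl) form a 4-chloroacetoacetate unit. C4 (OMe), C5 (H) and C6 (propyl) form a 3-oxohexanoate unit at the ester oxidation level.
- Ring A is therefore cut at C3–C4 and C1–C6. In the forward direction a 4-chloro-1,3-bis(silyloxy)diene, already esterified to the ring B phenol, is condensed with 1,1-dimethoxyhex-1-en-3-one under TiCl4 in a formal [3+3] reaction.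
- The diene comes from benzyl olivetolate by acylketene 4-O-acylation (chloroacetyl Meldrum's acid) and two silylations. The enone comes from 1,1-dimethoxyethene and butanoyl chloride.
- Ring order: ring B is bought as olivetol, ring A is built last in the key step, and hydrogenolysis then frees the acid.

Key step: step 8

Assumption: ring A is numbered from the carbon carrying the depside carbonyl (C1); the alkene geometries written for the silyl enol ether and the bis-silyl diene are those assumed to predominate and are lost on aromatisation.

**Route**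

Step 1
Reactants: 1 olivetol (5-pentylbenzene-1,3-diol)
Product: 2 olivetolic acid (2,4-dihydroxy-6-pentylbenzoic acid)
Conditions: MeOMgOCO2Me (2 M in DMF, excess), 120 °C, N2; then cold 2 M HCl
Reagents that add atoms: magnesium methyl carbonate, COC(=O)O[Mg]OC
Why: Ortho-carboxylation of a phenol with magnesium methyl carbonate (a Kolbe–Schmitt-type reaction driven by the chelated magnesium salicylate) is the established way from olivetol to olivetolic acid, the carboxyl entering ortho to one hydroxyl and para to the other.

Step 2
Reactants: 2 olivetolic acid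
Product: 3 benzyl 2,4-dihydroxy-6-pentylbenzoate
Conditions: BnBr (1.05 equiv), KHCO3 (1.2 equiv), DMF, rt
Reagents that add atoms: benzyl bromide, BrCc1ccccc1
Why: Bicarbonate deprotonates only the carboxylic acid, so SN2 O-alkylation of the carboxylate should give the benzyl ester and leave both phenols free.

Step 3
Reactants: 4 Meldrum's acid (2,2-dimethyl-1,3-dioxane-4,6-dione); 5 chloroacetyl chloride
Product: 6 5-(2-chloro-1-hydroxyethylidene)-2,2-dimethyl-1,3-dioxane-4,6-dione (chloroacetyl Meldrum's acid, enol form)
Conditions: pyridine (2 equiv), CH2Cl2, 0 °C → rt; wash with 1 M HCl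
Reagents that add atoms: none
Why: C-acylation of Meldrum's acid by an acid chloride with pyridine is the standard preparation of acyl Meldrum's acids, which are obtained as the hydrogen-bonded enols.

Step 4
Reactants: 3 benzyl 2,4-dihydroxy-6-pentylbenzoate; 6 chloroacetyl Meldrum's acid
Product: 8 benzyl 4-[(4-chloro-3-oxobutanoyl)oxy]-2-hydroxy-6-pentylbenzoate, via chloroacetylketene 7 (not isolated)
Conditions: 6 (1.2 equiv), toluene, 90–100 °C, N2 stream, until gas evolution stops
Reagents that add atoms: none
Why: Thermolysis of the acyl Meldrum's acid expels acetone and CO2 to give acylketene 7, which should be trapped by the free 4-OH of 3 (the 2-OH is held in a hydrogen bond to the ester carbonyl) in a standard acylketene acetoacetylation, so the later di-ortho-substituted ester is formed while its carbonyl is still unhindered.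

Step 5
Reactants: 9 1,1-dimethoxyethene; 10 butanoyl chloride
Product: 11 1,1-dimethoxyhex-1-en-3-one
Conditions: 9 (1.3 equiv), NEt3 (1.2 equiv), Et2O, 0 °C → rt; filter, distil under reduced pressure, store under argon
Reagents that add atoms: none
Why: C-acylation of the nucleophilic ketene acetal by the acid chloride, with NEt3 taking the proton from the dialkoxycarbenium intermediate, is the usual preparation of β-acyl ketene acetals; any ethylketene formed from 10 and NEt3 adds to 9 through the same zwitterion and should end as the same product.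

Step 6
Reactants: 8 benzyl 4-[(4-chloro-3-oxobutanoyl)oxy]-2-hydroxy-6-pentylbenzoate
Product: 12 benzyl 4-{[(2E)-4-chloro-3-(trimethylsilyloxy)but-2-enoyl]oxy}-6-pentyl-2-(trimethylsilyloxy)benzoate
Conditions: Me3SiCl (3 equiv), NEt3 (3 equiv), toluene, rt, 48 h; filter under argon, concentrate
Reagents that add atoms: chlorotrimethylsilane, C[Si](C)(C)Cl
Why: Soft enolisation and O-silylation with Me3SiCl/NEt3 should turn the β-keto ester into its 3-silyloxy-2-enoate and cap the ring B phenol, which is the first stage of the standard two-stage preparation of 1,3-bis(silyloxy)dienes.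

Step 7
Reactants: 12 benzyl 4-{[(2E)-4-chloro-3-(trimethylsilyloxy)but-2-enoyl]oxy}-6-pentyl-2-(trimethylsilyloxy)benzoate
Product: 13 benzyl 4-{[(1Z,3Z)-4-chloro-1,3-bis(trimethylsilyloxy)buta-1,3-dien-1-yl]oxy}-6-pentyl-2-(trimethylsilyloxy)benzoate
Conditions: 12 and Me3SiCl (1.5 equiv) in THF, −78 °C; LiN(iPr)2 (1.15 equiv) added dropwise, → −20 °C; concentrate, hexane, filter under argon; use crude at once
Reagents that add atoms: chlorotrimethylsilane, C[Si](C)(C)Cl
Why: γ-Deprotonation of the 3-silyloxy-2-enoate at the CH2Cl carbon by LiN(iPr)2 and O-silylation of the dienolate is the second stage of the standard diene preparation and is known for 4-chloroacetoacetates; the internal Me3SiCl quench at −78 °C should trap the dienolate before it can expel the ring B aryloxide.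

Step 8
Reactants: 13 benzyl 4-{[(1Z,3Z)-4-chloro-1,3-bis(trimethylsilyloxy)buta-1,3-dien-1-yl]oxy}-6-pentyl-2-(trimethylsilyloxy)benzoate; 11 1,1-dimethoxyhex-1-en-3-one
Product: 16 benzyl 4-[(3-chloro-2-hydroxy-4-methoxy-6-propylbenzoyl)oxy]-2-hydroxy-6-pentylbenzoate, via open-chain Michael adduct 14 (not isolated), via cyclic aldol adduct 15 (not isolated)
Conditions: 11 (1.3 equiv), TiCl4 (1.5 equiv), CH2Cl2, 4 Å MS, −78 °C → 20 °C, 14 h; then 1 M HCl
Reagents that add atoms: none
Why: Proposed new method: a formal [3+3] cyclocondensation run on a 1-aryloxy-1,3-bis(silyloxy)diene, the closest known reaction type being the TiCl4-mediated cyclization of alkyl-ester-derived 1,3-bis(silyloxy)buta-1,3-dienes (4-chloro dienes among them) with 1,1-dimethoxyalk-1-en-3-ones to 4-methoxysalicylates. TiCl4 binds the ketone of 11, the CHCl terminus of 13 adds to the C(OMe)2 carbon in a Mukaiyama–Michael step, and methoxide is expelled to give the vinylogous ester 14, which creates the C3–C4 bond of ring A. The central carbon of the remaining silyl enol ether then attacks the titanium-bound propyl ketone in an intramolecular Mukaiyama aldol reaction, a 6-(enolexo)-exo-trig closure that forms C1–C6 and gives 15; loss of water and enolisation of the C2 ketone aromatise ring A. No stereocentre has to be controlled, because the CHCl and carbinol centres of 14 and 15 vanish on aromatisation. Only one orientation is wanted, CHCl terminus onto C(OMe)2 and the central diene carbon onto the ketone; it should be secured because the terminal carbon of a 1,3-bis(silyloxy)diene is its most nucleophilic site and because the two methoxy donors make the TiCl4-bound enone react at its β-carbon, not at the carbonyl. The aryloxy group only weakens the distal ketene acetal, which reacts second and intramolecularly, and acidic work-up should free both phenols while the benzyl ester stays.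

Step 9
Reactants: 16 benzyl 4-[(3-chloro-2-hydroxy-4-methoxy-6-propylbenzoyl)oxy]-2-hydroxy-6-pentylbenzoate
Product: 17 4-[(3-chloro-2-hydroxy-4-methoxy-6-propylbenzoyl)oxy]-2-hydroxy-6-pentylbenzoic acid (target)
Conditions: H2 (1 atm), 5% Pd/C (palladium on carbon), EtOAc, rt; stop at full conversion
Reagents that add atoms: none
Why: Hydrogenolysis of a benzyl ester over palladium on carbon is fast at room temperature and atmospheric pressure in a neutral solvent, conditions under which the aryl chloride and the depside ester should be retained.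

**Compound list**

1 | olivetol (5-pentylbenzene-1,3-diol) | CCCCCc1cc(O)cc(O)c1 | starting material
2 | olivetolic acid (2,4-dihydroxy-6-pentylbenzoic acid) | CCCCCc1cc(O)cc(O)c1C(=O)O | intermediate
3 | benzyl 2,4-dihydroxy-6-pentylbenzoate | CCCCCc1cc(O)cc(O)c1C(=O)OCc1ccccc1 | intermediate
4 | Meldrum's acid (2,2-dimethyl-1,3-dioxane-4,6-dione) | CC1(C)OC(=O)CC(=O)O1 | starting material
5 | chloroacetyl chloride | ClCC(=O)Cl | starting material
6 | 5-(2-chloro-1-hydroxyethylidene)-2,2-dimethyl-1,3-dioxane-4,6-dione | CC1(C)OC(=O)C(=C(O)CCl)C(=O)O1 | intermediate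
7 | chloroacetylketene (4-chloro-3-oxobut-1-en-1-one), not isolated | O=C=CC(=O)CCl | intermediate
8 | benzyl 4-[(4-chloro-3-oxobutanoyl)oxy]-2-hydroxy-6-pentylbenzoate | CCCCCc1cc(OC(=O)CC(=O)CCl)cc(O)c1C(=O)OCc1ccccc1 | intermediate
9 | 1,1-dimethoxyethene | C=C(OC)OC | starting material
10 | butanoyl chloride | CCCC(=O)Cl | starting material
11 | 1,1-dimethoxyhex-1-en-3-one | CCCC(=O)C=C(OC)OC | intermediate
12 | benzyl 4-{[(2E)-4-chloro-3-(trimethylsilyloxy)but-2-enoyl]oxy}-6-pentyl-2-(trimethylsilyloxy)benzoate | CCCCCc1cc(OC(=O)/C=C(\CCl)O[Si](C)(C)C)cc(O[Si](C)(C)C)c1C(=O)OCc1ccccc1 | intermediate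
13 | benzyl 4-{[(1Z,3Z)-4-chloro-1,3-bis(trimethylsilyloxy)buta-1,3-dien-1-yl]oxy}-6-pentyl-2-(trimethylsilyloxy)benzoate | Cl/C=C(O[Si](C)(C)C)/C=C(O[Si](C)(C)C)/Oc1cc(O[Si](C)(C)C)c(C(=O)OCc2ccccc2)c(CCCCC)c1 | intermediate
14 | open-chain Michael adduct, not isolated: benzyl 4-{[4-chloro-5-methoxy-7-oxo-3-(trimethylsilyloxy)deca-2,5-dienoyl]oxy}-6-pentyl-2-(trimethylsilyloxy)benzoate (racemic at the CHCl carbon, alkene geometry undefined; drawn as the silyl enol ether, a titanium enolate being equally possible in the flask) | CCCC(=O)C=C(OC)C(Cl)C(O[Si](C)(C)C)=CC(=O)Oc1cc(O[Si](C)(C)C)c(C(=O)OCc2ccccc2)c(CCCCC)c1 | intermediate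
15 | cyclic aldol adduct, not isolated: benzyl 4-[(3-chloro-6-hydroxy-4-methoxy-2-oxo-6-propylcyclohex-4-ene-1-carbonyl)oxy]-6-pentyl-2-(trimethylsilyloxy)benzoate (mixture of diastereomers; drawn as the free alcohol, titanium-bound in the flask) | CCCC1(O)C=C(OC)C(Cl)C(=O)C1C(=O)Oc1cc(O[Si](C)(C)C)c(C(=O)OCc2ccccc2)c(CCCCC)c1 | intermediate
16 | benzyl 4-[(3-chloro-2-hydroxy-4-methoxy-6-propylbenzoyl)oxy]-2-hydroxy-6-pentylbenzoate | CCCCCc1cc(OC(=O)c2c(CCC)cc(OC)c(Cl)c2O)cc(O)c1C(=O)OCc1ccccc1 | intermediate
17 | 4-[(3-chloro-2-hydroxy-4-methoxy-6-propylbenzoyl)oxy]-2-hydroxy-6-pentylbenzoic acid | CCCCCc1cc(OC(=O)c2c(CCC)cc(OC)c(Cl)c2O)cc(O)c1C(=O)O | target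

**Step count**

Total steps: 9. Longest linear sequence: 7 steps (steps 1, 2, 4, 6, 7, 8 and 9, from olivetol).

**Steps most likely to fail**

1. Step 8 (Proposed new method). The aryloxy-substituted ketene acetal may give up the ring B phenoxide under TiCl4 (fragmentation towards an acylketene), or the sequence may stop after the Michael stage, so that work-up returns open-chain keto ester instead of ring A.
Fallback, using known chemistry: ring A is built on a benzyl ester and the depside bond is made afterwards. It sets out from 6, 11 and 3 and comes back to the route at 16. Thermolysis of 6 in toluene with benzyl alcohol should give benzyl 4-chloro-3-oxobutanoate F1. Me3SiCl/NEt3 should then give benzyl (2E)-4-chloro-3-(trimethylsilyloxy)but-2-enoate F2. LiN(iPr)2/Me3SiCl at −78 °C should give {[(1Z,3Z)-1-(benzyloxy)-4-chlorobuta-1,3-diene-1,3-diyl]bis(oxy)}bis(trimethylsilane) F3. The TiCl4-mediated [3+3] cyclization of this alkyl-ester diene with 11 (the established substrate class) should give benzyl 3-chloro-2-hydroxy-4-methoxy-6-propylbenzoate F4. Hydrogenolysis (H2, Pd/C, EtOAc) should give 3-chloro-2-hydroxy-4-methoxy-6-propylbenzoic acid F5. Esterification of F5 with the 4-OH of 3 through the mixed trifluoroacetic anhydride ((CF3CO)2O, toluene, rt), the usual coupling for hindered depside acids, should give 16.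

2. Step 7. The lithium dienolate of the aryl ester may expel the ring B aryloxide (E1cB ketene formation) before it is silylated, or LiN(iPr)2 may deprotonate the benzylic position of the pentyl chain next to the ring B ester.
Fallback: the diene is made without any anionic intermediate. It sets out from 8 and comes back at 13, bypassing 12. Soft enolisation in one operation (Me3SiOTf 3.3 equiv, NEt3 3.5 equiv, Et2O, 0 °C) should silylate the phenol, the ketone enol and, through O-silylation of the ester carbonyl and γ-deprotonation by the amine, the ester oxygen. This fallback makes no compound outside the list (F0).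

3. Step 5. Chloride may demethylate the dialkoxycarbenium intermediate to methyl 3-oxohexanoate, ketene-derived cyclobutanone by-products may persist, and the moisture-sensitive product may hydrolyse during isolation.
Fallback: the ketene acetal is made by substitution on a dichlorovinyl ketone. It sets out from 10 and comes back at 11. AlCl3-mediated acylation of 1,1-dichloroethene with 10 (CH2Cl2, 0 °C) should give 1,1,1-trichlorohexan-3-one F6. Dehydrochlorination with NEt3 should give 1,1-dichlorohex-1-en-3-one F7. Two equivalents of NaOMe (MeOH/Et2O, 0 °C) should replace both vinylic chlorides by addition–elimination to give 11.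

**Further compounds**

F1 | step 8 | benzyl 4-chloro-3-oxobutanoate | O=C(CCl)CC(=O)OCc1ccccc1
F2 | step 8 | benzyl (2E)-4-chloro-3-(trimethylsilyloxy)but-2-enoate | ClC/C(O[Si](C)(C)C)=C\C(=O)OCc1ccccc1
F3 | step 8 | {[(1Z,3Z)-1-(benzyloxy)-4-chlorobuta-1,3-diene-1,3-diyl]bis(oxy)}bis(trimethylsilane) | Cl/C=C(O[Si](C)(C)C)/C=C(O[Si](C)(C)C)/OCc1ccccc1
F4 | step 8 | benzyl 3-chloro-2-hydroxy-4-methoxy-6-propylbenzoate | CCCc1cc(OC)c(Cl)c(O)c1C(=O)OCc1ccccc1
F5 | step 8 | 3-chloro-2-hydroxy-4-methoxy-6-propylbenzoic acid | CCCc1cc(OC)c(Cl)c(O)c1C(=O)O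
F0 | step 7 | none | none
F6 | step 5 | 1,1,1-trichlorohexan-3-one | CCCC(=O)CC(Cl)(Cl)Cl
F7 | step 5 | 1,1-dichlorohex-1-en-3-one | CCCC(=O)C=C(Cl)Cl
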